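All runs stem from a simulated flask from invented constants, noise included.

- In the closed, stirred vessel, first and second end groups join at constant volume and temperature, and each joining makes a link. Second end groups, charged slightly short, are the limiting reagent.

- zeta: first end groups 0.75 M; second end groups 0.98 equiv; run made earlier
- flask: first end groups 1.5 M; second end groups 0.980 equiv; time 5.0 min

zeta run (percent of the first end groups charged)

| time / min | links / % | first end groups / % |
|---|---|---|
| 0.500 | 11 | 88 |
| 0.667 | 12 | 86 |
| 1.00 | 17 | 82 |
| 1.50 | 22 | 79 |
| 2.50 | 30 | 69 |
| 4.00 | 37 | 63 |
| 6.00 | 45 | 55 |

(standard deviation of a reading: 1.5 percentage points)

- the numbers in the tables scatter with a standard deviation of 1.5 percentage points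
- a reading or a percentage of links counts all its forms, free or not

- amount of links in percent of the first end groups charged, at 30 s, 2.0 min and 5.0 min

- The zeta run shows what a reading means. At 6.00 min, links of 45% and first end groups of 55% add up to 100%, so we read links as the conversion of first end groups.

- A step with two partners has a time scale of one over its rate constant times the concentration. We assume that each step here has two partners. Both runs are charged at 0.980 equiv, so equal conversion then falls at equal charge times time.

- This gives our rule, the clock factor, which is the new charge of first end groups over the zeta charge: 2.00. One minute in the new flask counts as that many zeta minutes.

- Reading 30 s in the new flask as 1.00 min of zeta time gives 17%, and reading 2.0 min as 4.00 min gives 37%. Both are readings with a scatter of 1.5 percentage points.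

- The time 5.0 min becomes 10.0 min, later than the last zeta reading, so we must extrapolate. Plain second-order joining at equal charges, which ours nearly are, makes links over first end groups grow in proportion to time. In the zeta run this ratio, as read, goes from 0.207 at 1.00 min to 0.818 at 6.00 min, which reads as a power of 0.766, less than one, and that power carries the scatter of both readings. Carrying that power forward gives a ratio of 1.21, or 54.8% links.

- The forecast gives 15%, 32% and 46%, lower than our figure at the last time, with the words “The reaction slows as links build up, which suggests links tie up the catalyst”.

- The new flask gives 17.9%, 39.3% and 55.6%, against our 17%, 37% and 54.8%.

    first end groups + second end groups → links + by-product (k = 0.350 /M/min)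
    2 second end groups → self-condensation product (k = 0.0740 /M/min)
    second end groups + links ⇌ idle adduct, settled at all times (K = 0.250 /M)
    second end groups ⇌ dormant form (K = 0.510, k = 0.400 /min)

- The step from second end groups to dormant form has one partner, with a relaxation half-life, by this step alone and both ways together, of 0.585 min, and at 0.500 min the new flask held 0.183 M of dormant form. The clock factor places 2.50 min of the new flask at 5.00 min of zeta time, midway between the zeta readings at 4.00 min and 6.00 min, whose mean is 41.0%. The new flask held links of 43.2% at that time.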